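The earlier runs and the new flask are calculated from invented constants; scatter was added.

Start from the time of reading: south-east stands 40 h and west 12 h, both later than the highest readings of the earlier runs, at 3.00 h, so reckon what D has lost since its peak.

| flask | L | X | remark | time |
|---|---|---|---|---|
| beta | 0.75 M | 0.50 M | run made earlier |  |
| delta | 1 M | 0.50 M | run made earlier |  |
| south-east | 0.50 M | 0.300 M |  | 40 h |
| west | 0.50 M | 0.500 M |  | 12 h |

- beta (time / h: D / %): 0.500: 25.6; 1.33: 47.3; 3.00: 56.8; 8.00: 53.6
- delta (time / h: D / %): 0.500: 29.2; 1.33: 49.8; 3.00: 61.1; 8.00: 55.0

(each reading ± 1 percentage point)

- in percentages every species weighs as the L in it: one E counts as two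
- the analysis behind the earlier runs scatters by 1 percentage point, standard deviation
- reactions considered so far: L <-> X; L -> D; X -> G; D <-> G; L + D -> E
- in a conversion X counts as not yet reacted

1. which of the two ends with the higher amount of D, in percent of the L and X together charged ("neither" if they lie within 2 percentage points) (south-east / west / neither)
2. D at the end, in percent of the L and X together charged, south-east
3. D at the end, in percent of the L and X together charged, west

Weigh the inputs before using them. One point of scatter on a peak reading shifts the reckoned answer by 1.76 % of itself. The same scatter on the fall from 3.00 h to 8.00 h puts 0.00352 h⁻¹ on the decay rate averaged over the two runs. That shifts the reckoned D by 13.0 % of itself in south-east and 3.17 % of itself in west, so the decay rate weighs more in south-east than in west.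

Now take the numbers. The crossing is the peak, where formation of D gives way to loss. Define the tail half-life of D, the time in which D halves after its peak, as read from the fall in both runs: 42.5 h. A straight line through the two peak readings against the L fraction of the charge gives peaks of 58.4 % for south-east and 50.3 % for west. Beta and delta both read lower at 8.00 h than at 3.00 h, so carry the decay on without a floor. My reckoning gives 31.9 % for south-east and 43.5 % for west.

The forecast names west as higher, with 42 % for south-east and 47 % for west, on a “drift towards an uncertain equilibrium”. Its south-east figure stands 10 percentage points above mine.

The flask gives west as higher, with 42.7 % there against 23.2 % in south-east. Run from the peak, the tail half-life gave 43.5 % for west and 31.9 % for south-east, the south-east figure 8.7 points above the flask. On the south-east charge read at 15 h, it gives 48.0 % against 45.0 % in the flask. Neither flask has come to rest at its reading, which is kinetic rather than thermodynamic control. Ten times the time takes D in west to 5.27 % at 120 h and in south-east to 3.77 % at 400 h.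

    L ⇌ X (K = 0.430, k = 0.0840 h⁻¹)
    L → D (k = 1.20 h⁻¹)
    X → G (k = 0.560 h⁻¹)
    D ⇌ G (K = 25.0, k = 0.0290 h⁻¹)
    L + D → E (k = 0.0690 L mol⁻¹ h⁻¹)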